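In a one-step world the substrate has a single time constant and a single end; this substrate meets a fork.

| flask | substrate | reagent | time | remark |
|---|---|---|---|---|
| elm | 0.25 M | 1.50 equiv (fed, over 8.0 d) | 12 d | all else is in the flask from the start; the feed brings no volume worth counting |
| larch | 0.25 M | 1.50 equiv | 12 d | everything together at the start |
| cedar | 0.25 M | 1.50 equiv (in portions, 4, over 8.0 d) | 12 d | first portion at the start, last at 8.0 d |
| maple | 0.25 M (fed, over 8.0 d) | 1.50 equiv | 12 d | all else is in the flask from the start; the feed brings no volume worth counting |

    substrate + reagent ⇌ intermediate A (K1 = 47 L mol⁻¹, k1 = 8.52 × 10⁻⁵ L mol⁻¹ s⁻¹)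
    reagent + intermediate A → side product A (k2 = 2.14 × 10⁻⁵ L mol⁻¹ s⁻¹)
    substrate → intermediate B (k3 = 9.22 × 10⁻⁶ s⁻¹)
    reagent + intermediate A → side product B (k4 = 2.45 × 10⁻⁵ L mol⁻¹ s⁻¹)
    reagent + intermediate B ⇌ intermediate C (K5 = 54.1 L mol⁻¹, k5 = 9.48 × 10⁻⁶ L mol⁻¹ s⁻¹)
    reagent + intermediate C → target (k6 = 7.11 × 10⁻⁵ L mol⁻¹ s⁻¹)
    target ⇌ isomer of the product (K7 = 0.139, k7 = 8.22 × 10⁻⁶ s⁻¹)
    substrate + intermediate B → side product C (k8 = 1.38 × 10⁻⁵ L mol⁻¹ s⁻¹)

- a species is counted by the substrate in it: one side product C counts as two
- run time (elm): 12 d

1. which flask leads in amount of side product A, in percent of the substrate charged ("all alike" within 1.5 percentage points) (elm / larch / cedar / maple / all alike)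
2. how much side product A is there at the end, in percent of the substrate charged: elm
3. how much side product A is there at the end, in percent of the substrate charged: larch
4. how much side product A is there at the end, in percent of the substrate charged: cedar
5. how much side product A is there at the end, in percent of the substrate charged: maple

Substrate goes by itself to intermediate B at k3, and with reagent to intermediate A at k1 times the reagent, a pseudo-first-order rate. I write the reagent r as a fraction of the substrate charge. The fork level, the value of r at which the two ways run equally fast, is k3/(k1·cA) = 0.433. Intermediate A then takes a second reagent, and side product A gets the share k2/(k2+k4) = 0.466 of what passes.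

In larch r starts at 1.50 equiv, so the fork sends 0.776 to intermediate A. Each pass costs two reagents, so that fork would need 1.55, more than the charge, and it must slide. By its step to intermediate C alone, intermediate B has a half-life of 2.3 d, longer than the substrate's time constant of 0.281 d, so in this reckoning I leave that use out. I solve both ends: suppose r ends at the fork level, where the fork stands at 0.5. The mean fork is then 0.638, but the reagent balance allows 0.534. Joined, that is 0.586, which gives 27.3% of side product A and leaves r at 0.328.

The weak link is intermediate A returning to substrate at k1/K1. That return equals the forward use at r = 0.158, and my reckoned end value of r in larch, which leaves out the uptake by intermediate B, is twice that. Counting the return, the fork runs from 0.758 to 0.339, the join falls to 0.567, and I commit to 26.4% for larch.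

In elm the feed has brought 0.235 by the time 1/k3 = 1.26 d, and the first portion in cedar is 0.375, both below the fork level. Maple has the full reagent waiting, so by hand I can't part it from larch.

The forecast names larch, with 26% there, 24% in maple, 9.3% in elm and 9.1% in cedar, holding for the slow flasks that “reagent is scarce early, so substrate drains to intermediate B”.

Larch gives 26.1%, maple 23.7%, cedar 9.54% and elm 5.92%, so larch leads by 2.4 percentage points over maple, against a margin of 1.5 points. Larch's reagent stands at 0.107 of the substrate charge after 12.0 d, below the fork level of 0.433. The neighbour flask with 2.50 equiv of reagent ends with 0.604, above it. The share times the fork gives 39.7% at its charge and 27.2% at its end, and that flask stands at 36.4%.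

(Its constants are assumed.)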